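**Assumption:** CIP analysis of the given SMILES gives (S) at the lavandulyl C2, and the route is built for that enantiomer. The facial sense of the chiral carbene catalyst in step 3 is assigned by analogy, not established.

## Retrosynthetic overview

1. Target 16 ⇒ aldol condensation and desilylation of acetophenone 11 with bis-silylated 2,4-dihydroxybenzaldehyde 13.
2. 11 ⇒ Wittig isopropylidenation of aldehyde 10 ⇒ Fukuyama reduction of thioester 9 (the aryl ketone is not touched).
3. 9 ⇒ key bond ArCH2–CH: carbene-generated homoenolate of dienal 3 (nucleophilic β-carbon) adds to the methide carbon of o-quinone methide 7. This formal [4+3] annulation sets the stereocentre, and the lactone is opened with EtSH in the same flask.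
4. 7 ⇐ sulfone 6 ⇐ acetophenone 4 + CH2O + sulfinate; 3 ⇐ methacrolein 1 + formyl ylide 2.
5. Rings: both benzene rings are bought. The only ring made is the transient seven-membered lactone 8, which is opened again.

## Route

**Step 1**
Reactants: 1 methacrolein; 2 (triphenylphosphoranylidene)acetaldehyde
Product: 3 (2E)-4-methylpenta-2,4-dienal
Conditions: 1 (3 equiv), trace BHT, PhMe, 80 °C, sealed tube, 16 h; distil
Reagents that add atoms: none
Why: Wittig olefination with a stabilised formyl ylide gives the (E)-enal, and excess volatile methacrolein suppresses a second homologation.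

**Step 2**
Reactants: 4 1-(2,4-dihydroxy-6-methoxyphenyl)ethan-1-one
Product: 6 1-[2,4-dihydroxy-6-methoxy-3-[(4-methylbenzenesulfonyl)methyl]phenyl]ethan-1-one, via hydroxymethyl ketone 5 (not isolated)
Conditions: (CH2O)n (1.05 equiv), TolSO2Na (3 equiv), HCO2H/H2O 1:1, rt, 24 h; crystallise
Reagents that add atoms: formaldehyde (from paraformaldehyde), C=O; sodium p-toluenesulfinate, Cc1ccc(cc1)S(=O)[O-].[Na+]
Why: Lederer–Manasse hydroxymethylation followed by acid-promoted substitution of the benzylic alcohol by sulfinate (three-component sulfonylmethylation of phenols); C3, flanked by two hydroxyls, is doubly ortho-activated and less hindered than C5, excess sulfinate outcompetes diarylmethane formation, and the minor C5 isomer is removed by crystallisation.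

**Step 3**
Reactants: 6 sulfone from step 2; 3 (2E)-4-methylpenta-2,4-dienal
Product: 9 S-ethyl (3R)-3-[(3-acetyl-2,6-dihydroxy-4-methoxyphenyl)methyl]-4-methylpent-4-enethioate, via o-quinone methide 7 (not isolated), via benzoxepinone lactone 8 (not isolated)
Conditions: 3 (2 equiv), (5aR,10bS)-2-mesityl-5a,10b-dihydro-4H,6H-indeno[2,1-b][1,2,4]triazolo[4,3-d][1,4]oxazin-2-ium tetrafluoroborate (15 mol%), K2CO3 (1.6 equiv), 4 Å MS, THF, 0 °C to rt, 6 added over 6 h; then EtSH (5 equiv), Et3N (2 equiv), rt, 2 h
Reagents that add atoms: ethanethiol, CCS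
Why: Proposed new method: base-induced 1,4-elimination of sulfinate from 6 releases the acyl-stabilised o-quinone methide 7 at low concentration while the chiral triazolylidene turns dienal 3 into its extended Breslow intermediate, a homoenolate whose β-carbon (normally electrophilic) attacks the equally electrophilic methide carbon of 7; tautomerisation to the acyl azolium and O-acylation by the freed phenoxide close lactone 8 (formal [4+3] annulation; closest precedent is the carbene-catalysed [4+3] annulation of β-aryl enals with o-quinone methides), and ethanethiolate then trans-acylates the activated aryl ester to 9; the stereocentre is set in the C–C bond formation because the fused indane of the catalyst blocks one face of the planar homoenolate, giving the (R) β-carbon (sense by analogy; the (5aS,10bR) antipode is equally available if the first run shows the opposite sense), and closure on either phenol oxygen leads to the same 9.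

**Step 4**
Reactants: 9 thioester from step 3
Product: 10 (3R)-3-[(3-acetyl-2,6-dihydroxy-4-methoxyphenyl)methyl]-4-methylpent-4-enal (in equilibrium with its seven-membered lactol)
Conditions: Et3SiH (4 equiv), Pd/CaCO3 poisoned with Pb(OAc)2 (10 mol% Pd), acetone, rt; dilute citric acid work-up
Reagents that add atoms: none
Why: Fukuyama reduction: zerovalent palladium inserts into the C–S bond and the silane delivers hydride, so only the thioester is reduced while the aryl methyl ketone stays intact, the poisoned catalyst spares the 1,1-disubstituted alkene, and the stereocentre is not involved.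

**Step 5**
Reactants: 10 aldehyde from step 4
Product: 11 1-[2,4-dihydroxy-6-methoxy-3-[(2S)-5-methyl-2-(prop-1-en-2-yl)hex-4-en-1-yl]phenyl]ethan-1-one
Conditions: iPrPPh3I (4.5 equiv), n-BuLi (4.3 equiv), THF, 0 °C; then 10, −78 °C to rt; aq NH4Cl
Reagents that add atoms: isopropyltriphenylphosphonium iodide, CC(C)[P+](c1ccccc1)(c1ccccc1)c1ccccc1.[I-]
Why: Wittig olefination of the aldehyde with the non-stabilised isopropylidene ylide builds the prenyl terminus; surplus ylide holds the phenols as phenoxides, the hindered chelated aryl ketone does not react, and the stereocentre is untouched (the descriptor changes from R to S only through CIP priorities).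

**Step 6**
Reactants: 12 2,4-dihydroxybenzaldehyde
Product: 13 2,4-bis[(tert-butyldimethylsilyl)oxy]benzaldehyde
Conditions: TBSCl (2.5 equiv), imidazole (5 equiv), DMF, 0 °C to rt
Reagents that add atoms: tert-butyldimethylsilyl chloride, CC(C)(C)[Si](C)(C)Cl
Why: Standard imidazole-mediated silylation of both phenols removes the phenoxide deactivation of the aldehyde and gives groups that come off later without acid.

**Step 7**
Reactants: 11 acetophenone from step 5; 13 silylated aldehyde from step 6
Product: 16 (2E)-1-[2,4-dihydroxy-6-methoxy-3-[(2S)-5-methyl-2-(prop-1-en-2-yl)hex-4-en-1-yl]phenyl]-3-(2,4-dihydroxyphenyl)prop-2-en-1-one, via aldol adduct 14 (not isolated), via bis-silyl chalcone 15 (not isolated)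
Conditions: LiN(SiMe3)2 (3.05 equiv), THF, −78 to 0 °C; then 13 (1.3 equiv), −78 °C to rt, 16 h; then AcOH (6 equiv), Bu4NF (3 equiv), 0 °C to rt
Reagents that add atoms: none
Why: Claisen–Schmidt condensation (aldol addition, then E1cB dehydration to the thermodynamic (E)-enone) of the lithium trianion of 11, a protocol known for unprotected prenylated 2'-hydroxyacetophenones, with the base matched to the three acidic protons so that no free amide attacks the aldehyde; buffered fluoride then cleaves the aryl silyl ethers without acid, so the lavandulyl alkenes and the 2'-hydroxychalcone survive and the stereocentre is unchanged.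

## Compound list

1 | methacrolein | CC(=C)C=O | starting material
2 | (triphenylphosphoranylidene)acetaldehyde | O=CC=P(c1ccccc1)(c1ccccc1)c1ccccc1 | starting material
3 | (2E)-4-methylpenta-2,4-dienal | CC(=C)/C=C/C=O | intermediate
4 | 1-(2,4-dihydroxy-6-methoxyphenyl)ethan-1-one | CC(=O)c1c(O)cc(O)cc1OC | starting material
5 | 1-[2,4-dihydroxy-3-(hydroxymethyl)-6-methoxyphenyl]ethan-1-one | CC(=O)c1c(OC)cc(O)c(CO)c1O | intermediate (not isolated)
6 | 1-[2,4-dihydroxy-6-methoxy-3-[(4-methylbenzenesulfonyl)methyl]phenyl]ethan-1-one | CC(=O)c1c(OC)cc(O)c(CS(=O)(=O)c2ccc(C)cc2)c1O | intermediate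
7 | 4-acetyl-5-hydroxy-3-methoxy-6-methylidenecyclohexa-2,4-dien-1-one (o-quinone methide) | CC(=O)C1=C(O)C(=C)C(=O)C=C1OC | intermediate (not isolated)
8 | (4R)-7-acetyl-6-hydroxy-8-methoxy-4-(prop-1-en-2-yl)-4,5-dihydro-1-benzoxepin-2(3H)-one | C=C(C)[C@H]1CC(=O)Oc2cc(OC)c(C(C)=O)c(O)c2C1 | intermediate (not isolated)
9 | S-ethyl (3R)-3-[(3-acetyl-2,6-dihydroxy-4-methoxyphenyl)methyl]-4-methylpent-4-enethioate | C=C(C)[C@@H](CC(=O)SCC)Cc1c(O)cc(OC)c(C(C)=O)c1O | intermediate
10 | (3R)-3-[(3-acetyl-2,6-dihydroxy-4-methoxyphenyl)methyl]-4-methylpent-4-enal | C=C(C)[C@@H](CC=O)Cc1c(O)cc(OC)c(C(C)=O)c1O | intermediate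
11 | 1-[2,4-dihydroxy-6-methoxy-3-[(2S)-5-methyl-2-(prop-1-en-2-yl)hex-4-en-1-yl]phenyl]ethan-1-one | C=C(C)[C@@H](CC=C(C)C)Cc1c(O)cc(OC)c(C(C)=O)c1O | intermediate
12 | 2,4-dihydroxybenzaldehyde | O=Cc1ccc(O)cc1O | starting material
13 | 2,4-bis[(tert-butyldimethylsilyl)oxy]benzaldehyde | O=Cc1ccc(O[Si](C)(C)C(C)(C)C)cc1O[Si](C)(C)C(C)(C)C | intermediate
14 | 3-[2,4-bis[(tert-butyldimethylsilyl)oxy]phenyl]-1-[2,4-dihydroxy-6-methoxy-3-[(2S)-5-methyl-2-(prop-1-en-2-yl)hex-4-en-1-yl]phenyl]-3-hydroxypropan-1-one (both carbinol epimers) | C=C(C)[C@@H](CC=C(C)C)Cc1c(O)cc(OC)c(C(=O)CC(O)c2ccc(O[Si](C)(C)C(C)(C)C)cc2O[Si](C)(C)C(C)(C)C)c1O | intermediate (not isolated)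
15 | (2E)-3-[2,4-bis[(tert-butyldimethylsilyl)oxy]phenyl]-1-[2,4-dihydroxy-6-methoxy-3-[(2S)-5-methyl-2-(prop-1-en-2-yl)hex-4-en-1-yl]phenyl]prop-2-en-1-one | C=C(C)[C@@H](CC=C(C)C)Cc1c(O)cc(OC)c(C(=O)/C=C/c2ccc(O[Si](C)(C)C(C)(C)C)cc2O[Si](C)(C)C(C)(C)C)c1O | intermediate (not isolated)
16 | (2E)-1-[2,4-dihydroxy-6-methoxy-3-[(2S)-5-methyl-2-(prop-1-en-2-yl)hex-4-en-1-yl]phenyl]-3-(2,4-dihydroxyphenyl)prop-2-en-1-one | C=C(C)[C@@H](CC=C(C)C)Cc1c(O)cc(OC)c(C(=O)/C=C/c2ccc(O)cc2O)c1O | target

## Count and risks

Total steps: 7. Longest linear sequence: 5 (4 → 6 → 9 → 10 → 11 → 16; the branch from 1 is equally long).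

**Step 3 (most likely to fail).** The dienal homoenolate may attack through its terminal carbon instead of the β-carbon. The remaining acidic phenol may protonate the β-carbon and divert the reaction to the [4+2] dihydrocoumarin. The o-quinone methide may oligomerise or capture the carbene.
Fallback, from methacrolein 1 (with 2 and 6) back to 9: mask the isopropenyl group as a saturated primary selenide so the enal has a single nucleophilic site. Conjugate addition of PhSeH to 1 (cat. Et3N, CH2Cl2, 0 °C) gives 2-methyl-3-(phenylselanyl)propanal F1. Wittig reaction with 2 gives (2E)-4-methyl-5-(phenylselanyl)pent-2-enal F2. The same carbene-catalysed annulation with 6 and EtSH opening gives S-ethyl (3R)-3-[(3-acetyl-2,6-dihydroxy-4-methoxyphenyl)methyl]-4-methyl-5-(phenylselanyl)pentanethioate F3 as both C4 epimers, which converge. Oxidation with H2O2/pyridine and selenoxide syn-elimination, which can only take the C4 hydrogen, unveils the isopropenyl group and returns 9.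

**Step 2.** The one-pot sulfonylmethylation may give the C5 regioisomer, bis-substitution or methylene-bridged dimers.
Fallback, from 4 back to 6: go through an isolable amine. Mannich aminomethylation (Me2NH, aq CH2O, EtOH, rt) with a mild, self-limiting iminium electrophile gives 1-[3-[(dimethylamino)methyl]-2,4-dihydroxy-6-methoxyphenyl]ethan-1-one F4, which is purified from its regioisomer by acid–base extraction and crystallisation of the hydrochloride. Heating F4 with TolSO2Na in HCO2H exchanges the amine for sulfinate by elimination–addition and returns 6.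

**Step 7.** Silyl migration to the lithium phenoxides before condensation would unmask the para-phenoxide of the aldehyde and stall the aldol. The telescoped fluoride step may also promote chalcone-to-flavanone closure.
Fallback, from 12 (with 11) back to 16: switch to hydroxide-stable acetals and an isolated chalcone. MOMCl/iPr2NEt converts 12 into 2,4-bis(methoxymethoxy)benzaldehyde F5. Claisen–Schmidt condensation with 11 in aqueous KOH/EtOH at rt gives (2E)-3-[2,4-bis(methoxymethoxy)phenyl]-1-[2,4-dihydroxy-6-methoxy-3-[(2S)-5-methyl-2-(prop-1-en-2-yl)hex-4-en-1-yl]phenyl]prop-2-en-1-one F6. Brief treatment with HCl in MeOH at rt, quenched at first full conversion, returns 16.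

## Further compounds

F1 | step 3 | 2-methyl-3-(phenylselanyl)propanal (racemic) | CC(C[Se]c1ccccc1)C=O
F2 | step 3 | (2E)-4-methyl-5-(phenylselanyl)pent-2-enal (racemic) | CC(C[Se]c1ccccc1)/C=C/C=O
F3 | step 3 | S-ethyl (3R)-3-[(3-acetyl-2,6-dihydroxy-4-methoxyphenyl)methyl]-4-methyl-5-(phenylselanyl)pentanethioate (both C4 epimers) | CC(C[Se]c1ccccc1)[C@@H](CC(=O)SCC)Cc1c(O)cc(OC)c(C(C)=O)c1O
F4 | step 2 | 1-[3-[(dimethylamino)methyl]-2,4-dihydroxy-6-methoxyphenyl]ethan-1-one | CN(C)Cc1c(O)cc(OC)c(C(C)=O)c1O
F5 | step 7 | 2,4-bis(methoxymethoxy)benzaldehyde | COCOc1ccc(C=O)c(OCOC)c1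
F6 | step 7 | (2E)-3-[2,4-bis(methoxymethoxy)phenyl]-1-[2,4-dihydroxy-6-methoxy-3-[(2S)-5-methyl-2-(prop-1-en-2-yl)hex-4-en-1-yl]phenyl]prop-2-en-1-one | C=C(C)[C@@H](CC=C(C)C)Cc1c(O)cc(OC)c(C(=O)/C=C/c2ccc(OCOC)cc2OCOC)c1O
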